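## Retrosynthetic overview

1. Ring C (pyranone) is made last, by Algar–Flynn–Oyamada closure of a chalcone. The chalcone is the Claisen–Schmidt union of a ring A acetophenone with O-protected 8-hydroxy-2,2-dimethyl-2H-chromene-6-carbaldehyde (ring B fused to pyran ring D).
2. Ring A: the 1,1-dimethylallyl group comes from the aromatic Claisen rearrangement of symmetric 4-O-prenylphloroacetophenone. Its bulk then decides which ortho hydroxyl stays free and becomes O1 of ring C, which places the group at C8.
3. Ring D is cut at C2–C3. Enabling feature: on ring B the pyran oxygen O1 (on C8a) and the phenolic oxygen on C8 are ortho neighbours and C2 bears two methyl groups, so O1–C2(CH3)2 plus O–C8 is a ring-opened catechol acetonide. C3=C4 on C4a is a styrene whose end carbon lies 1,6 to C2.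
4. The precursor is therefore a 7-[(E)-2-silylvinyl]-2,2-dimethyl-1,3-benzodioxole-5-carbaldehyde. One silyl-triflate-catalysed isomerisation turns the temporary dioxole ring into ring D, makes the quaternary C2–C3 bond and the C3=C4 alkene, tells the two catechol oxygens apart and uncovers the C8 oxygen.
5. Order of ring formation: temporary dioxole ring, ring D (key step), ring C.

Key step: step 4

Remark: the target holds no stereocentre, and its only stereo-element, the C3=C4 alkene of ring D, is cis by ring constraint. Compounds 1 and 9 and all reagents listed under "Reagents that add atoms" are taken as commercial.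

## Route

Step 1
Reactants: 1 5-iodovanillin (4-hydroxy-3-iodo-5-methoxybenzaldehyde)
Product: 2 3,4-dihydroxy-5-iodobenzaldehyde
Conditions: AlCl3 (1.2 equiv), pyridine (4.5 equiv), CH2Cl2, reflux; then 2 M aq HCl
Reagents that add atoms: none
Why: Chelation-assisted Lewis-acid cleavage of an aryl methyl ether: AlCl3 binds the free 4-OH and the neighbouring methoxy oxygen in a five-membered chelate and pyridine removes the methyl group by SN2, a standard demethylation of ortho-hydroxyanisoles that should leave the aldehyde and the C–I bond untouched.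

Step 2
Reactants: 2 3,4-dihydroxy-5-iodobenzaldehyde
Product: 3 7-iodo-2,2-dimethyl-1,3-benzodioxole-5-carbaldehyde
Conditions: 2,2-dimethoxypropane (5 equiv), p-TsOH·H2O (5 mol %), toluene, reflux, distillate returned through 4 Å molecular sieves; 1 M aq HCl wash
Reagents that add atoms: 2,2-dimethoxypropane, COC(C)(C)OC
Why: Acid-catalysed transketalisation of a catechol, pulled forward by removal of methanol; the 1,3-benzodioxole ring masks both phenols and at the same time loads the future C2 with its two methyl groups at the ketone oxidation level.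

Step 3
Reactants: 3 7-iodo-2,2-dimethyl-1,3-benzodioxole-5-carbaldehyde
Product: 4 2,2-dimethyl-7-[(E)-2-(trimethylsilyl)ethenyl]-1,3-benzodioxole-5-carbaldehyde
Conditions: vinyltrimethylsilane (2 equiv), Pd(OAc)2 (3 mol %), PPh3 (6 mol %), AgNO3 (1 equiv), Et3N (1.2 equiv), MeCN, 50 °C
Reagents that add atoms: vinyltrimethylsilane, C=C[Si](C)(C)C
Why: Mizoroki–Heck arylation of a vinylsilane at its unsubstituted carbon; the silver salt strips iodide from the arylpalladium intermediate, which is known to suppress loss of silicon, and syn β-hydride elimination should give the (E)-alkene.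

Step 4
Reactants: 4 2,2-dimethyl-7-[(E)-2-(trimethylsilyl)ethenyl]-1,3-benzodioxole-5-carbaldehyde
Product: 7 8-hydroxy-2,2-dimethyl-2H-chromene-6-carbaldehyde, via oxocarbenium triflate 5 (not isolated), via silyl ether 6 (not isolated)
Conditions: Me3SiOTf (20 mol %), 2,6-di-tert-butyl-4-methylpyridine (10 mol %), dry CH2Cl2 (0.01 M), −40 °C to rt; then aq citric acid, THF, rt
Reagents that add atoms: none
Why: Proposed new method: Me3SiOTf silylates a ketal oxygen of 4 and the adjoining C2–O bond breaks; opening that leaves the charge on O3 (next to C4–H) can only re-close, whereas opening that silylates O3 and leaves the charge on O1 (next to C7 with the vinylsilane) gives ion pair 5, whose electrophilic C(CH3)2 carbon lies 1,6 to the silicon-bearing alkene carbon. That carbon attacks in a 6-endo-trig closure (endocyclic to both the C=C and the C=O+ bond, formally a disrotatory oxonia-6π electrocyclisation), which makes the C2–C3 bond and a C4 cation that is benzylic, conjugated with the ortho ring oxygen and β to silicon; loss of Me3Si+ to triflate gives 6 and returns Me3SiOTf, so the step is a catalytic isomerisation driven by the trade of a C–Si and a C–O bond for a C–C and a Si–O bond. The closest known reaction types are the vinylsilane-terminated Prins cyclisation of acetal-derived oxocarbenium ions to dihydropyrans, the Lewis-acid opening of 4-alkenyl-1,3-dioxolanes that starts a Prins–pinacol sequence, and the alkylative opening of 1,3-benzodioxoles by organometallic reagents; new is their union in the ring expansion of a catechol ketal. The step needs 6-endo over 5-exo closure, and the substrate secures it because attack through the aryl-bearing alkene carbon would put the charge α to silicon on a non-benzylic carbon; since closure leans on benzylic and oxygen stabilisation and silicon only has to leave afterwards, the (E)-geometry from step 3 should be tolerated (a ring flip of the cation aligns C–Si with the empty orbital). High dilution and the hindered pyridine hold back cationic oligomerisation and proton-mediated side reactions, and the aldehyde is meta to the cationic carbon and binds the silyl Lewis acid only weakly and reversibly. No stereocentre is formed, the ring fixes the alkene as cis, and the mild acid work-up hydrolyses aryl silyl ether 6 to phenol 7.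

Step 5
Reactants: 7 8-hydroxy-2,2-dimethyl-2H-chromene-6-carbaldehyde
Product: 8 8-(methoxymethoxy)-2,2-dimethyl-2H-chromene-6-carbaldehyde
Conditions: MeOCH2Cl (1.3 equiv), iPr2NEt (2 equiv), CH2Cl2, 0 °C to rt
Reagents that add atoms: chloromethyl methyl ether, COCCl
Why: Williamson-type O-alkylation of the only phenol; the acetal survives the basic and peroxidic steps 9 and 10 and leaves under mild acid.

Step 6
Reactants: 9 2,4,6-trihydroxyacetophenone
Product: 10 1-[2,6-dihydroxy-4-(3-methylbut-2-enyloxy)phenyl]ethanone
Conditions: prenyl bromide (1.0 equiv), K2CO3 (1.1 equiv), acetone, reflux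
Reagents that add atoms: prenyl bromide (1-bromo-3-methylbut-2-ene), CC(C)=CCBr
Why: Williamson ether synthesis under weak-base conditions: the 4-OH is the only hydroxyl not hydrogen-bonded to the acetyl group and the most acidic one, so one equivalent of the allylic bromide should react there, and K2CO3 in acetone favours O- over C-alkylation.

Step 7
Reactants: 10 1-[2,6-dihydroxy-4-(3-methylbut-2-enyloxy)phenyl]ethanone
Product: 12 1-[2,4,6-trihydroxy-3-(2-methylbut-3-en-2-yl)phenyl]ethanone, via ortho-dienone 11 (not isolated)
Conditions: N,N-diethylaniline, 200 °C, sealed tube, argon, short heating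
Reagents that add atoms: none
Why: Aromatic Claisen rearrangement: the suprafacial [3,3] shift inverts the prenyl unit and joins its dimethyl-substituted carbon to the ortho carbon to give dienone 11, which enolises to 12; C3 and C5 of 10 are equivalent by symmetry and the para position carries the acetyl group, so only one constitution can arise.

Step 8
Reactants: 12 1-[2,4,6-trihydroxy-3-(2-methylbut-3-en-2-yl)phenyl]ethanone
Product: 13 1-[2-hydroxy-4,6-bis(methoxymethoxy)-3-(2-methylbut-3-en-2-yl)phenyl]ethanone
Conditions: MeOCH2Cl (2.2 equiv), iPr2NEt (3 equiv), CH2Cl2, 0 °C to rt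
Reagents that add atoms: chloromethyl methyl ether, COCCl
Why: Selective Williamson-type O-alkylation: the non-chelated 4-OH and the less hindered 6-OH react, while the 2-OH, wedged between the acetyl group and the quaternary carbon and hydrogen-bonded to C=O, should stay free, and this is the oxygen that must become O1 of ring C.

Step 9
Reactants: 13 1-[2-hydroxy-4,6-bis(methoxymethoxy)-3-(2-methylbut-3-en-2-yl)phenyl]ethanone; 8 8-(methoxymethoxy)-2,2-dimethyl-2H-chromene-6-carbaldehyde
Product: 14 (E)-1-[2-hydroxy-4,6-bis(methoxymethoxy)-3-(2-methylbut-3-en-2-yl)phenyl]-3-[8-(methoxymethoxy)-2,2-dimethyl-2H-chromen-6-yl]prop-2-en-1-one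
Conditions: KOH (50 % aq), EtOH, rt
Reagents that add atoms: none
Why: Claisen–Schmidt condensation (aldol addition, then E1cB loss of water) between the only enolisable ketone and a non-enolisable aldehyde; the conjugated (E)-enone is the thermodynamic product.

Step 10
Reactants: 14 the (E)-chalcone of step 9
Product: 16 3-hydroxy-5,7-bis(methoxymethoxy)-2-[8-(methoxymethoxy)-2,2-dimethyl-2H-chromen-6-yl]-8-(2-methylbut-3-en-2-yl)-4H-chromen-4-one, via trans-dihydroflavonol 15 (not isolated)
Conditions: H2O2 (30 % aq), NaOH (4 M aq), MeOH, 0 °C to rt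
Reagents that add atoms: hydrogen peroxide, OO
Why: Algar–Flynn–Oyamada reaction: hydroperoxide oxidises the enone while the free phenoxide closes ring C at the β-carbon to give racemic trans-dihydroflavonol 15, which excess alkaline peroxide dehydrogenates to flat flavonol 16; the two isolated, electron-rich alkenes are inert to nucleophilic peroxide.

Step 11
Reactants: 16 the tris(methoxymethyl) flavonol of step 10
Product: 17 broussonol A, 3,5,7-trihydroxy-2-(8-hydroxy-2,2-dimethyl-2H-chromen-6-yl)-8-(2-methylbut-3-en-2-yl)-4H-chromen-4-one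
Conditions: HCl (3 M aq), MeOH, 45 °C, short reaction time
Reagents that add atoms: none
Why: Acid-catalysed acetal exchange with methanol removes all three methoxymethyl groups; the acetal oxygens are far more basic than the monosubstituted vinyl group (which could only give a secondary cation) and the conjugated ring D alkene, so mild acid at moderate temperature should spare both.

## Compound list

1 | 5-iodovanillin (4-hydroxy-3-iodo-5-methoxybenzaldehyde) | COc1cc(C=O)cc(I)c1O | starting material
2 | 3,4-dihydroxy-5-iodobenzaldehyde | O=Cc1cc(O)c(O)c(I)c1 | intermediate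
3 | 7-iodo-2,2-dimethyl-1,3-benzodioxole-5-carbaldehyde | CC1(C)Oc2cc(C=O)cc(I)c2O1 | intermediate
4 | 2,2-dimethyl-7-[(E)-2-(trimethylsilyl)ethenyl]-1,3-benzodioxole-5-carbaldehyde | CC1(C)Oc2cc(C=O)cc(/C=C/[Si](C)(C)C)c2O1 | intermediate
5 | {4-formyl-2-[(E)-2-(trimethylsilyl)ethenyl]-6-(trimethylsilyloxy)phenyl}(propan-2-ylidene)oxonium triflate (not isolated) | C[Si](C)(C)Oc1cc(C=O)cc(/C=C/[Si](C)(C)C)c1[O+]=C(C)C.[O-]S(=O)(=O)C(F)(F)F | intermediate
6 | 2,2-dimethyl-8-(trimethylsilyloxy)-2H-chromene-6-carbaldehyde (not isolated) | C[Si](C)(C)Oc1cc(C=O)cc2c1OC(C)(C)C=C2 | intermediate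
7 | 8-hydroxy-2,2-dimethyl-2H-chromene-6-carbaldehyde | Oc1cc(C=O)cc2c1OC(C)(C)C=C2 | intermediate
8 | 8-(methoxymethoxy)-2,2-dimethyl-2H-chromene-6-carbaldehyde | COCOc1cc(C=O)cc2c1OC(C)(C)C=C2 | intermediate
9 | 2,4,6-trihydroxyacetophenone | CC(=O)c1c(O)cc(O)cc1O | starting material
10 | 1-[2,6-dihydroxy-4-(3-methylbut-2-enyloxy)phenyl]ethanone | CC(=O)c1c(O)cc(OCC=C(C)C)cc1O | intermediate
11 | 4-acetyl-3,5-dihydroxy-6-(2-methylbut-3-en-2-yl)cyclohexa-2,4-dien-1-one (racemic, transient, not isolated) | O=C1C=C(O)C(C(C)=O)=C(O)C1C(C)(C)C=C | intermediate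
12 | 1-[2,4,6-trihydroxy-3-(2-methylbut-3-en-2-yl)phenyl]ethanone | CC(=O)c1c(O)c(C(C)(C)C=C)c(O)cc1O | intermediate
13 | 1-[2-hydroxy-4,6-bis(methoxymethoxy)-3-(2-methylbut-3-en-2-yl)phenyl]ethanone | CC(=O)c1c(O)c(C(C)(C)C=C)c(OCOC)cc1OCOC | intermediate
14 | (E)-1-[2-hydroxy-4,6-bis(methoxymethoxy)-3-(2-methylbut-3-en-2-yl)phenyl]-3-[8-(methoxymethoxy)-2,2-dimethyl-2H-chromen-6-yl]prop-2-en-1-one | C=CC(C)(C)c1c(O)c(C(=O)/C=C/c2cc(OCOC)c3c(c2)C=CC(C)(C)O3)c(OCOC)cc1OCOC | intermediate
15 | trans-3-hydroxy-5,7-bis(methoxymethoxy)-2-[8-(methoxymethoxy)-2,2-dimethyl-2H-chromen-6-yl]-8-(2-methylbut-3-en-2-yl)chroman-4-one (racemic, the 2R,3R enantiomer is drawn, not isolated) | COCOc1cc(cc2C=CC(C)(C)Oc12)[C@@H]3[C@H](C(=O)c4c(OCOC)cc(OCOC)c(C(C)(C)C=C)c4O3)O | intermediate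
16 | 3-hydroxy-5,7-bis(methoxymethoxy)-2-[8-(methoxymethoxy)-2,2-dimethyl-2H-chromen-6-yl]-8-(2-methylbut-3-en-2-yl)-4H-chromen-4-one | C=CC(C)(C)c1c(OCOC)cc(OCOC)c2c(=O)c(O)c(-c3cc(OCOC)c4c(c3)C=CC(C)(C)O4)oc12 | intermediate
17 | broussonol A | C=CC(C)(C)c1c(O)cc(O)c2c(=O)c(O)c(-c3cc(O)c4c(c3)C=CC(C)(C)O4)oc12 | target

## Step count and risks

Total steps: 11. Longest linear sequence: 8 (steps 1–5, then 9–11); the ring A branch (steps 6–8) joins at step 9.

**1. Step 4 (labelled step).**
- What may go wrong: ionisation of the electron-poor aryl ketal may be too slow. The ion pair may also drain before the ring closes, through proton loss, hydrolysis by adventitious water or intermolecular cationic coupling of the styrene units.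
- Fallback (known chemistry, ring D closed at O1–C2 instead): it sets out from 3 and comes back at 7.
- Sonogashira coupling of 3 with 2-methylbut-3-yn-2-ol (PdCl2(PPh3)2, CuI, Et3N) should give 7-(3-hydroxy-3-methylbut-1-ynyl)-2,2-dimethyl-1,3-benzodioxole-5-carbaldehyde F1.
- Semihydrogenation (H2, Pd/CaCO3 poisoned with Pb(OAc)2, quinoline) should give 7-[(Z)-3-hydroxy-3-methylbut-1-enyl]-2,2-dimethyl-1,3-benzodioxole-5-carbaldehyde F2.
- Aqueous trifluoroacetic acid then hydrolyses the ketal to 3,4-dihydroxy-5-[(Z)-3-hydroxy-3-methylbut-1-enyl]benzaldehyde F3. Its 4-OH, the only hydroxyl ortho to the side chain, cyclodehydrates onto the tertiary allylic carbon to give 7.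

**2. Step 7.**
- What may go wrong: at the rearrangement temperature the prenyl ether may fragment with loss of the C5 unit. The freshly formed ortho-(1,1-dimethylallyl)phenol, flanked by two hydroxyls, may react further by hydrogen shift and allyl isomerisation or by ring closure of a hydroxyl onto the vinyl group.
- Fallback (the phenol is intercepted as it forms and released in a separate cold step): it sets out from 10 and comes back at 12.
- The rearrangement is run in N,N-diethylaniline with butanoic anhydride. Every phenol, including the one freed by the [3,3] shift, is then acylated at once to give 2-acetyl-4-(2-methylbut-3-en-2-yl)benzene-1,3,5-triyl tributanoate F4.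
- K2CO3 in MeOH at rt then cleaves the three esters to give 12.

**3. Step 10.**
- What may go wrong: the 6'-alkoxy group and the bulky group next to the phenoxide may divert ring closure to the α-carbon (five-membered closure). They may also slow closure so much that oxidative cleavage of the enone takes over.
- Fallback (ring C closed first, the C3 oxygen added afterwards): it sets out from 14 and comes back at 16.
- Dehydrogenative cyclisation with DDQ (1,4-dioxane, reflux) should give 5,7-bis(methoxymethoxy)-2-[8-(methoxymethoxy)-2,2-dimethyl-2H-chromen-6-yl]-8-(2-methylbut-3-en-2-yl)-4H-chromen-4-one F5.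
- C3-lithiation with LiN(iPr)2 (THF, −78 °C) and trapping with B(OMe)3 gives the corresponding dimethyl flavon-3-ylboronate F6.
- Oxidation in the same flask with H2O2/AcOH at 0 °C gives 16.

## Further compounds

F1 | step 4 | 7-(3-hydroxy-3-methylbut-1-ynyl)-2,2-dimethyl-1,3-benzodioxole-5-carbaldehyde | CC1(C)Oc2cc(C=O)cc(C#CC(C)(C)O)c2O1
F2 | step 4 | 7-[(Z)-3-hydroxy-3-methylbut-1-enyl]-2,2-dimethyl-1,3-benzodioxole-5-carbaldehyde | CC1(C)Oc2cc(C=O)cc(/C=C\C(C)(C)O)c2O1
F3 | step 4 | 3,4-dihydroxy-5-[(Z)-3-hydroxy-3-methylbut-1-enyl]benzaldehyde | O=Cc1cc(O)c(O)c(/C=C\C(C)(C)O)c1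
F4 | step 7 | 2-acetyl-4-(2-methylbut-3-en-2-yl)benzene-1,3,5-triyl tributanoate | CC(=O)c1c(OC(=O)CCC)cc(OC(=O)CCC)c(C(C)(C)C=C)c1OC(=O)CCC
F5 | step 10 | 5,7-bis(methoxymethoxy)-2-[8-(methoxymethoxy)-2,2-dimethyl-2H-chromen-6-yl]-8-(2-methylbut-3-en-2-yl)-4H-chromen-4-one | C=CC(C)(C)c1c(OCOC)cc(OCOC)c2c(=O)cc(-c3cc(OCOC)c4c(c3)C=CC(C)(C)O4)oc12
F6 | step 10 | dimethyl {5,7-bis(methoxymethoxy)-2-[8-(methoxymethoxy)-2,2-dimethyl-2H-chromen-6-yl]-8-(2-methylbut-3-en-2-yl)-4-oxo-4H-chromen-3-yl}boronate | C=CC(C)(C)c1c(OCOC)cc(OCOC)c2c(=O)c(B(OC)OC)c(-c3cc(OCOC)c4c(c3)C=CC(C)(C)O4)oc12
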